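**Strategy.** Ring B (C5–C10) is cut at C9–C10 and C5=C6, leaving a ring A ketone and a four-carbon acylacrylate. Because C4 is quaternary, the C5 ketone can enolise only towards C10, and the axial C14 methyl, held by the trans-fused 3,13-acetonide, shields one face of that enolate. One Robinson annulation therefore forges the C10 quaternary centre, brings in C11 as the C9 ester and leaves a C5=C6–C7 enone whose ketone can be deprotonated only at C8, where C12 and the tertiary hydroxyl are installed later. The precursor is the acetonide of (2S,3R)-3-hydroxy-2-(hydroxymethyl)-2-methylcyclohexanone carrying the C10 methyl.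

Key step: step 5

Remark: locants are those of the drimane skeleton (ring A = C1–C5, C10; ring B = C5–C10; C11 on C9, C12 on C8, C13 and C14 on C4, C15 on C10); "syn/anti to C15" refers to the ring faces.
Remark: the (R)-BINAP ligand in step 2 is assigned by analogy with the sense of induction known for acyclic β-hydroxy ketones; if the sense were opposite in this cyclic case, the (S)-ligand would be used.

Step 1
Reactants: 1 2-methylcyclohexane-1,3-dione
Product: 2 2-(hydroxymethyl)-2-methylcyclohexane-1,3-dione
Conditions: 37% aq. CH2O, Et3N (cat.), THF/H2O, 20 °C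
Reagents that add atoms: formaldehyde, C=O
Why: Aldol hydroxymethylation of the acidic 1,3-dione forms the C4–C13 bond at carbon and avoids the O-alkylation expected from chloromethyl ethers with such enolates; no stereocentre is formed.

Step 2
Reactants: 2 2-(hydroxymethyl)-2-methylcyclohexane-1,3-dione
Product: 3 (2S,3R)-3-hydroxy-2-(hydroxymethyl)-2-methylcyclohexan-1-one (3R,4S in drimane locants; ring hydroxyl trans to CH2OH and cis to CH3)
Conditions: H2 (50 atm), RuCl2[(R)-BINAP] (1 mol%), MeOH, 35 °C
Reagents that add atoms: none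
Why: Hydroxyl-directed asymmetric hydrogenation of the Noyori type: the CH2OH group and one carbonyl chelate ruthenium, so hydride can reach that carbonyl only on the face that carries C13 and O3 ends trans to C13 and cis to C14 (an undirected hydride donor would be expected to attack anti to the larger CH2OR group and give the other relationship), while the ligand selects one of the two enantiotopic carbonyls and so fixes C3 as R and C4 as S; the remaining carbonyl is the mismatched one and cannot be chelated by the new equatorial hydroxyl, so reduction should stop at the hydroxy ketone.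

Step 3
Reactants: 3 (2S,3R)-3-hydroxy-2-(hydroxymethyl)-2-methylcyclohexan-1-one
Product: 4 3,13-acetonide of 3 (trans-fused 2,2-dimethyl-1,3-dioxane on the cyclohexanone; C5 ketone; C14 methyl axial; 3R,4S)
Conditions: Me2C(OMe)2, PPTS (cat.), CH2Cl2, 20 °C
Reagents that add atoms: 2,2-dimethoxypropane, COC(C)(C)OC
Why: Acid-catalysed transacetalisation engages the only 1,3-diol, and because O3 and C13 are trans the dioxane is trans-fused with both ring bonds equatorial, which locks the C14 methyl axial; no new stereocentre.

Step 4
Reactants: 4 3,13-acetonide ketone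
Product: 5 C10-methyl acetonide ketone, the annulation precursor (3R,4S; mixture of C10 epimers)
Conditions: LiN(i-Pr)2, THF, −78 °C; MeI, −78 → 0 °C
Reagents that add atoms: iodomethane, CI
Why: Enolate alkylation that is regiospecific because the ketone has α-hydrogens only at C10 (C4 is quaternary); the C10 configuration is irrelevant since this carbon becomes the enolate carbon of step 5.

Step 5
Reactants: 5 C10-methyl acetonide ketone; 6 methyl (E)-4-oxopent-2-enoate
Product: 9 methyl (3R,4S,9R,10S)-3,13-(isopropylidenedioxy)-7-oxo-12-nordrim-5-en-11-oate, via diketo ester 7 (not isolated), via ketol 8 (not isolated)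
Conditions: LiN(i-Pr)2, THF, −78 → 0 °C; 6, −78 °C; then NaOMe (0.3 equiv), MeOH, 0 → 45 °C
Reagents that add atoms: none
Why: Robinson annulation (Michael addition, then aldol condensation): the lithium enolate, which can form only at C10, should add to the acceptor at the ester-bearing carbon β to its ketone (the ketone being the stronger activating group), and methoxide should then convert the 1,5-diketone 7 into its methyl-ketone enolate, which attacks C5 and loses water by E1cB to leave the C5=C6 enone. The closest known reaction is the annulation of 2,2,6-trisubstituted cyclohexanones with methyl vinyl ketone to 4,4,10-trimethyl octalones, run here with a β-acylacrylate as acceptor. Ring B closes by a 6-(enolendo)-exo-trig aldol, the enolate C6=C7 bond lying inside the new ring and the C5 carbonyl oxygen outside it. C10 is controlled by the axial C14 methyl, which the trans-fused acetonide holds syn-axial to one face of the enolate, so the acceptor should bond to the opposite face and C15 should end syn to C14. C9 is set kinetically by the E geometry of the acceptor in a lithium-bridged synclinal transition state that already has the shape of ring B, with the acetyl arm over the enolate oxygen and the ester anti to C5, that is in the future equatorial position syn to C15, and the cyclodehydration is kept mild so that this ester α-centre is not equilibrated. The step needs Michael regioselectivity and facial selectivity at C10 and C9 but no regiocontrol of enolisation, because C4 carries no hydrogen.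

Step 6
Reactants: 9 enone ester
Product: 10 methyl (3R,4S,9R,10S)-3,13-(isopropylidenedioxy)-7-oxodrim-5-en-11-oate (mixture of C8 epimers)
Conditions: LiN(i-Pr)2, THF, −78 °C; MeI, −78 → −20 °C
Reagents that add atoms: iodomethane, CI
Why: Alkylation of the cross-conjugated enolate: C6 is vinylic and the enone has no γ-hydrogen (C4 and C10 are quaternary), so the ketone can be deprotonated only at C8 and C12 enters there regiospecifically; the C8 configuration is erased in step 7.

Step 7
Reactants: 10 8-methyl enone
Product: 11 methyl (3R,4S,8R,9S,10S)-8-hydroxy-3,13-(isopropylidenedioxy)-7-oxodrim-5-en-11-oate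
Conditions: KN(SiMe3)2, THF, −78 °C; 2-(phenylsulfonyl)-3-phenyloxaziridine, −78 °C; AcOH
Reagents that add atoms: 2-(phenylsulfonyl)-3-phenyloxaziridine, O=S(=O)(c1ccccc1)N1OC1c1ccccc1
Why: Davis α-hydroxylation of the tetrasubstituted C7–C8 potassium enolate (again the only one possible): oxygen should be delivered to the face of C8 anti to the pseudoaxial C15 methyl and the C9 ester, so the hydroxyl ends anti to C15 and C12 syn to it, which is the C8 arrangement of the target.

Step 8
Reactants: 11 hydroxy enone
Product: 12 methyl (3R,4S,5S,8R,9S,10R)-8-hydroxy-3,13-(isopropylidenedioxy)-7-oxodriman-11-oate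
Conditions: H2 (3 atm), 10% Pd/C, EtOAc, 20 °C
Reagents that add atoms: none
Why: Heterogeneous hydrogenation of the enone C5=C6 bond from the face opposite the two syn-axial methyls C14 and C15 should place H5 anti to C15 and give the trans-decalin.

Step 9
Reactants: 12 saturated hydroxy ketone
Product: 13 methyl (3R,4S,5S,8R,9S,10R)-8-hydroxy-3,13-(isopropylidenedioxy)-7-(trifluoromethylsulfonyloxy)drim-6-en-11-oate
Conditions: LiN(i-Pr)2 (2.2 equiv), THF, −78 °C; N-(5-chloropyridin-2-yl)bis(trifluoromethanesulfonimide), −78 °C; AcOH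
Reagents that add atoms: N-(5-chloropyridin-2-yl)bis(trifluoromethanesulfonimide), O=S(=O)(N(c1ccc(Cl)cn1)S(=O)(=O)C(F)(F)F)C(F)(F)F
Why: Enol triflate formation from the lithium enolate, which is regiospecific because C8 is now quaternary and the ketone can enolise only towards C6; the low temperature and lithium counter-ion should keep the C8 alkoxide from retro-aldol cleavage.

Step 10
Reactants: 13 enol triflate
Product: 14 methyl (3R,4S,5S,8S,9S,10R)-8-hydroxy-3,13-(isopropylidenedioxy)drim-6-en-11-oate
Conditions: Pd(OAc)2 (5 mol%), PPh3, HCO2H, Bu3N, DMF, 60 °C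
Reagents that add atoms: none
Why: Palladium-catalysed formate reduction of the enol triflate (oxidative addition to zerovalent palladium, formate exchange, decarboxylation, reductive elimination) replaces C7–O by C7–H under buffered conditions that should spare the acetonide, the ester and the tertiary alcohol.

Step 11
Reactants: 14 alkene
Product: 15 methyl (3R,4S,5S,8S,9S,10R)-8-hydroxy-3,13-(isopropylidenedioxy)driman-11-oate
Conditions: H2 (1 atm), 10% Pd/C, EtOAc, 20 °C
Reagents that add atoms: none
Why: Hydrogenation of the cis-disubstituted C6=C7 alkene completes the removal of the C7 oxygen without creating a stereocentre.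

Step 12
Reactants: 15 hydroxy ester
Product: 16 (3R,4S,5S,8S,9R,10R)-3,13-(isopropylidenedioxy)drimane-8,11-diol
Conditions: LiAlH4, THF, 0 → 40 °C; then Na2SO4·10H2O
Reagents that add atoms: none
Why: Hydride reduction of the hindered C9 methyl ester to the C11 primary alcohol, the standard conversion of β-hydroxy esters into 1,3-diols; no stereocentre is touched.

Step 13
Reactants: 16 diol; 17 7-hydroxycoumarin
Product: 18 7-{[(3R,4S,5S,8S,9R,10R)-8-hydroxy-3,13-(isopropylidenedioxy)driman-11-yl]oxy}-2H-chromen-2-one
Conditions: PPh3, i-PrO2CN=NCO2i-Pr, THF, 0 → 45 °C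
Reagents that add atoms: none
Why: Mitsunobu etherification: only the primary C11 hydroxyl is activated (the C8 hydroxyl is tertiary) and the acidic phenol displaces it by SN2 at a CH2 carbon, so no stereocentre is involved.

Step 14
Reactants: 18 coumarin ether acetonide
Product: 19 7-{[(3R,4S,5S,8S,9R,10R)-3,8,13-trihydroxydriman-11-yl]oxy}-2H-chromen-2-one
Conditions: AcOH/H2O/THF (3:1:1), 45 °C
Reagents that add atoms: none
Why: Mild acid hydrolysis of the acetonide should free the C3 and C13 hydroxyls without dehydrating the tertiary C8 alcohol or cleaving the aryl ether or the lactone.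

Step 15
Reactants: 19 triol; 20 angelic acid
Product: 22 (3R,4S,5S,8S,9R,10R)-3,8-dihydroxy-11-[(2-oxo-2H-chromen-7-yl)oxy]driman-13-yl (Z)-2-methylbut-2-enoate (target), via mixed anhydride 21 (not isolated)
Conditions: 20, 2,4,6-Cl3C6H2COCl, Et3N, toluene, 20 °C; then 19 (slight excess of anhydride only), 75 °C
Reagents that add atoms: none
Why: Yamaguchi-type acylation through the mixed anhydride without an acyl-transfer catalyst, conditions chosen because they transfer (Z)-2-methylbut-2-enoyl groups without isomerisation to the tiglate; the primary C13 hydroxyl should be acylated in preference to the secondary C3 and tertiary C8 hydroxyls.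

**Compound list**

1 | 2-methylcyclohexane-1,3-dione | CC1C(=O)CCCC1=O | starting material
2 | 2-(hydroxymethyl)-2-methylcyclohexane-1,3-dione | OCC1(C)C(=O)CCCC1=O | intermediate
3 | (2S,3R)-3-hydroxy-2-(hydroxymethyl)-2-methylcyclohexan-1-one | OC[C@]1(C)C(=O)CCC[C@H]1O | intermediate
4 | trans-fused 3,13-acetonide of 3 (3R,4S; C5 ketone) | CC1(C)OC[C@]2(C)C(=O)CCC[C@H]2O1 | intermediate
5 | C10-methyl acetonide ketone, precursor of the key step (3R,4S; C10 epimers) | CC1(C)OC[C@]2(C)C(=O)C(C)CC[C@H]2O1 | intermediate
6 | methyl (E)-4-oxopent-2-enoate | COC(=O)/C=C/C(C)=O | starting material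
7 | methyl (3R,4S,9R,10S)-3,13-(isopropylidenedioxy)-5,7-dioxo-12-nor-5,6-secodriman-11-oate (Michael adduct) | CC1(C)OC[C@]2(C)C(=O)[C@](C)([C@@H](CC(C)=O)C(=O)OC)CC[C@H]2O1 | intermediate
8 | methyl (3R,4S,9R,10S)-5-hydroxy-3,13-(isopropylidenedioxy)-7-oxo-12-nordriman-11-oate (aldol; C5 configuration unassigned) | CC1(C)OC[C@]2(C)C3(O)CC(=O)C[C@@H](C(=O)OC)[C@]3(C)CC[C@H]2O1 | intermediate
9 | methyl (3R,4S,9R,10S)-3,13-(isopropylidenedioxy)-7-oxo-12-nordrim-5-en-11-oate, product of the key step | CC1(C)OC[C@]2(C)C3=CC(=O)C[C@@H](C(=O)OC)[C@]3(C)CC[C@H]2O1 | intermediate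
10 | methyl (3R,4S,9R,10S)-3,13-(isopropylidenedioxy)-7-oxodrim-5-en-11-oate (C8 epimers) | CC1(C)OC[C@]2(C)C3=CC(=O)C(C)[C@@H](C(=O)OC)[C@]3(C)CC[C@H]2O1 | intermediate
11 | methyl (3R,4S,8R,9S,10S)-8-hydroxy-3,13-(isopropylidenedioxy)-7-oxodrim-5-en-11-oate | CC1(C)OC[C@]2(C)C3=CC(=O)[C@](C)(O)[C@@H](C(=O)OC)[C@]3(C)CC[C@H]2O1 | intermediate
12 | methyl (3R,4S,5S,8R,9S,10R)-8-hydroxy-3,13-(isopropylidenedioxy)-7-oxodriman-11-oate | CC1(C)OC[C@]2(C)[C@H]3CC(=O)[C@](C)(O)[C@@H](C(=O)OC)[C@]3(C)CC[C@H]2O1 | intermediate
13 | methyl (3R,4S,5S,8R,9S,10R)-8-hydroxy-3,13-(isopropylidenedioxy)-7-(trifluoromethylsulfonyloxy)drim-6-en-11-oate | CC1(C)OC[C@]2(C)[C@H]3C=C(OS(=O)(=O)C(F)(F)F)[C@](C)(O)[C@@H](C(=O)OC)[C@]3(C)CC[C@H]2O1 | intermediate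
14 | methyl (3R,4S,5S,8S,9S,10R)-8-hydroxy-3,13-(isopropylidenedioxy)drim-6-en-11-oate | CC1(C)OC[C@]2(C)[C@H]3C=C[C@](C)(O)[C@@H](C(=O)OC)[C@]3(C)CC[C@H]2O1 | intermediate
15 | methyl (3R,4S,5S,8S,9S,10R)-8-hydroxy-3,13-(isopropylidenedioxy)driman-11-oate | CC1(C)OC[C@]2(C)[C@H]3CC[C@](C)(O)[C@@H](C(=O)OC)[C@]3(C)CC[C@H]2O1 | intermediate
16 | (3R,4S,5S,8S,9R,10R)-3,13-(isopropylidenedioxy)drimane-8,11-diol | CC1(C)OC[C@]2(C)[C@H]3CC[C@](C)(O)[C@@H](CO)[C@]3(C)CC[C@H]2O1 | intermediate
17 | 7-hydroxycoumarin | Oc1ccc2ccc(=O)oc2c1 | starting material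
18 | 7-{[(3R,4S,5S,8S,9R,10R)-8-hydroxy-3,13-(isopropylidenedioxy)driman-11-yl]oxy}-2H-chromen-2-one | CC1(C)OC[C@]2(C)[C@H]3CC[C@](C)(O)[C@@H](COc4ccc5ccc(=O)oc5c4)[C@]3(C)CC[C@H]2O1 | intermediate
19 | 7-{[(3R,4S,5S,8S,9R,10R)-3,8,13-trihydroxydriman-11-yl]oxy}-2H-chromen-2-one | OC[C@]1(C)[C@H]2CC[C@](C)(O)[C@@H](COc3ccc4ccc(=O)oc4c3)[C@]2(C)CC[C@H]1O | intermediate
20 | angelic acid, (Z)-2-methylbut-2-enoic acid | C/C=C(/C)C(=O)O | starting material
21 | (Z)-2-methylbut-2-enoic 2,4,6-trichlorobenzoic anhydride | C/C=C(/C)C(=O)OC(=O)c1c(Cl)cc(Cl)cc1Cl | intermediate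
22 | (3R,4S,5S,8S,9R,10R)-3,8-dihydroxy-11-[(2-oxo-2H-chromen-7-yl)oxy]driman-13-yl (Z)-2-methylbut-2-enoate | C/C=C(/C)C(=O)OC[C@]1(C)[C@H]2CC[C@](C)(O)[C@@H](COc3ccc4ccc(=O)oc4c3)[C@]2(C)CC[C@H]1O | target

**Totals.** 15 steps; longest linear sequence 15 steps (1 → 22); 6, 17 and 20 enter as purchased reactants.

**Steps most likely to fail**

Step 5. The anionic conjugate addition may be overtaken by base-induced self-condensation of the acceptor and by retro-Michael cleavage of the congested C9–C10 bond, and control of C9 may be lost through poor acceptor-face selection or equilibration during the closure. The fallback sets out from 5 and returns at 9. The ketone is converted with Me3SiOTf/Et3N into its trimethylsilyl enol ether F1. A Mukaiyama–Michael addition to 6 (TiCl4/Ti(Oi-Pr)4, CH2Cl2, −78 °C) should then give the isolated diketo ester 7 without any basic species, and 7 is cyclodehydrated separately (KOt-Bu, t-BuOH) through 8 to 9. Should 9 be a C9 mixture, IBX in DMSO at 75 °C should dehydrogenate the only available α-position to the cross-conjugated dienone F2. Zn in AcOH/THF at 0 °C should then reduce the doubly activated C8=C9 bond with protonation of C9 anti to C15, which would return 9 as the single epimer.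

Step 2. Chelate-directed hydride transfer may be slowed by the quaternary centre, the ruthenium alkoxide may lose formaldehyde by retro-aldol cleavage, or the two carbonyls may be poorly differentiated. The fallback sets out from 2 and returns at 3. Silylation (t-BuMe2SiCl, imidazole) gives the silyl ether dione F3. Corey–Bakshi–Shibata reduction with (R)-2-methyl-CBS-oxazaborolidine and BH3·SMe2 is an outer-sphere hydride transfer expected to place the hydroxyl cis to the larger CH2OSi group, and should give the (2S,3S) hydroxy ketone F4 with C4 correct and C3 epimeric. Mitsunobu inversion with 4-nitrobenzoic acid (PPh3, i-PrO2CN=NCO2i-Pr; slow at this neopentyl carbinol but established) gives the (2S,3R) 4-nitrobenzoate F5. Methanolysis (K2CO3, MeOH, 0 °C) gives the silyl ether F6, and aqueous HF in MeCN releases 3.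

Step 13. SN2 displacement at the β-branched C11, flanked by two quaternary carbons, may be too slow, so that the activated alcohol is diverted to elimination or to alkylation of the hydrazide. The fallback sets out from 16 and returns at 18 with the polarity reversed: the alcohol 16 serves as nucleophile in a palladium-catalysed C–O coupling with purchased 7-bromocoumarin (Pd2(dba)3, t-BuBrettPhos, Cs2CO3, toluene, 90 °C), in which the tertiary C8 hydroxyl should not react; this fallback makes no compound outside the list (F0).

**Further compounds**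

F1 | step 5 | trimethylsilyl enol ether of 5 (C5=C10; 3R,4S) | CC1(C)OC[C@]2(C)C(O[Si](C)(C)C)=C(C)CC[C@H]2O1
F2 | step 5 | methyl (3R,4S,10R)-3,13-(isopropylidenedioxy)-7-oxo-12-nordrima-5,8-dien-11-oate | CC1(C)OC[C@]2(C)C3=CC(=O)C=C(C(=O)OC)[C@]3(C)CC[C@H]2O1
F3 | step 2 | 2-[(tert-butyldimethylsilyloxy)methyl]-2-methylcyclohexane-1,3-dione | CC(C)(C)[Si](C)(C)OCC1(C)C(=O)CCCC1=O
F4 | step 2 | (2S,3S)-2-[(tert-butyldimethylsilyloxy)methyl]-3-hydroxy-2-methylcyclohexan-1-one | CC(C)(C)[Si](C)(C)OC[C@]1(C)C(=O)CCC[C@@H]1O
F5 | step 2 | (1R,2S)-2-[(tert-butyldimethylsilyloxy)methyl]-2-methyl-3-oxocyclohexyl 4-nitrobenzoate | CC(C)(C)[Si](C)(C)OC[C@]1(C)C(=O)CCC[C@H]1OC(=O)c1ccc(cc1)[N+](=O)[O-]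
F6 | step 2 | (2S,3R)-2-[(tert-butyldimethylsilyloxy)methyl]-3-hydroxy-2-methylcyclohexan-1-one | CC(C)(C)[Si](C)(C)OC[C@]1(C)C(=O)CCC[C@H]1O
F0 | step 13 | none | none
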